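**Assumptions (one line):** lignan numbering is used (C7/C8/C9 = guaiacyl-side chain, C7'/C8'/C9' = catechol-side chain), so the target is (7R,8R,7'S,8'R) with a 2,3-trans-3,4-cis oxolane; compounds 1, 2 and 5 are taken as commercial; in Step 3 the quinidine-derived catalyst is assumed to give the (2S,3S) acid (the quinine-derived pseudo-enantiomer is used if the sense is reversed).

## Retrosynthetic overview

1. Target 13 ⇐ deprotection (TIPS, then three aryl benzyl ethers) of 11.
2. C7–OH and C8–H ⇐ syn hydroboration–oxidation of the (E)-4-arylidene oxolane 10; E geometry plus attack anti to the C3 CH2OTIPS group gives 7R,8R.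
3. Oxolane ring ⇐ lactone reduction and Williamson ring closure (O7'→C9) from α-arylidene γ-lactone 8.
4. Lactone ring, C7'–C8' bond and both stereocentres ⇐ new catalytic asymmetric aldol–lactonisation of (E)-arylidenesuccinic anhydride 4 with aldehyde 5.
5. Anhydride 4 ⇐ Stobbe condensation of O-benzylvanillin 1 with dimethyl succinate 2. Ring order: γ-lactone (Step 3), opened (Step 6), re-closed as the oxolane (Step 7).

## Route

**Step 1**
Reactants: 1, 4-(benzyloxy)-3-methoxybenzaldehyde; 2, dimethyl succinate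
Product: 3, (2E)-2-[4-(benzyloxy)-3-methoxybenzylidene]butanedioic acid
Conditions: t-BuOK, t-BuOH, reflux; then 2 M NaOH (aq), reflux; HCl (aq)
Reagents that add atoms: sodium hydroxide/water, [Na+].[OH-] (one carboxyl O from ester hydrolysis)
Why: Stobbe condensation (aldol, paraconate lactone, E1cB opening) gives the alkylidene half-ester with the aryl trans to the conjugated carboxyl (E); in-pot saponification gives the diacid.

**Step 2**
Reactants: 3, (E)-arylidenesuccinic acid
Product: 4, (3E)-3-[4-(benzyloxy)-3-methoxybenzylidene]oxolane-2,5-dione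
Conditions: Ac2O, 80 °C
Reagents that add atoms: none
Why: Cyclodehydration of a 1,4-diacid to the five-membered anhydride; the E alkene is retained.

**Step 3 (new transformation)**
Reactants: 4, (E)-arylidenesuccinic anhydride; 5, 3,4-bis(benzyloxy)benzaldehyde
Product: 6, (2S,3S,4E)-2-[3,4-bis(benzyloxy)phenyl]-4-[4-(benzyloxy)-3-methoxybenzylidene]-5-oxooxolane-3-carboxylic acid (2,3-trans)
Conditions: N-[3,5-bis(trifluoromethyl)phenyl]-N'-(9-deoxy-epi-quinidin-9-yl)squaramide (10 mol%), MTBE, −30 °C → rt; acid–base extraction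
Reagents that add atoms: none
Why: Proposed new method: the catalyst's quinuclidine nitrogen deprotonates the C8' methylene of 4 (α to an anhydride carbonyl and allylic to the styrene) to a catalyst-bound dienolate while the squaramide N–H groups bind aldehyde 5; α-selective aldol addition forms C7'–C8' with catalyst-controlled facial selectivity (setting C7' S and the trans C8' centre), and the aldolate then acylates the distal conjugated anhydride carbonyl (5-exo) to close the γ-lactone and irreversibly release the C8' carboxylic acid; the closest known reaction type is the amine–squaramide-catalysed formal cycloaddition of enolisable homophthalic and arylsuccinic anhydrides with aldehydes (classically, the Fittig paraconic acid synthesis), which has not been shown for arylidenesuccinic anhydrides.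

**Step 4**
Reactants: 6, lactone acid
Product: 7, (3E,4R,5S)-5-[3,4-bis(benzyloxy)phenyl]-3-[4-(benzyloxy)-3-methoxybenzylidene]-4-(hydroxymethyl)oxolan-2-one
Conditions: BH3·SMe2, THF, 0 °C → rt
Reagents that add atoms: none
Why: Chemoselective borane reduction of a carboxylic acid (via the acyloxyborane), much faster than reduction of the lactone or hydroboration of the electron-poor conjugated alkene; no stereocentre is touched.

**Step 5**
Reactants: 7, hydroxymethyl lactone
Product: 8, (3E,4R,5S)-5-[3,4-bis(benzyloxy)phenyl]-3-[4-(benzyloxy)-3-methoxybenzylidene]-4-{[(triisopropylsilyl)oxy]methyl}oxolan-2-one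
Conditions: TIPSCl, imidazole, DMF, rt
Reagents that add atoms: triisopropylsilyl chloride, CC(C)[Si](Cl)(C(C)C)C(C)C
Why: Silylation of the primary alcohol under non-basic conditions (avoids translactonisation); the bulky TIPS group resists 1,3-migration and later shields the lower ring face.

**Step 6**
Reactants: 8, TIPS-protected arylidene lactone
Product: 9, (1S,2R,3E)-1-[3,4-bis(benzyloxy)phenyl]-3-[4-(benzyloxy)-3-methoxybenzylidene]-2-{[(triisopropylsilyl)oxy]methyl}butane-1,4-diol
Conditions: DIBAL-H (3.5 equiv), CH2Cl2, −78 → 0 °C; Rochelle salt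
Reagents that add atoms: none
Why: 1,2-Reduction of an α-alkylidene lactone to the 2-alkylidene-1,4-diol; alkene geometry and both stereocentres are unchanged.

**Step 7**
Reactants: 9, diol
Product: 10, (2S,3R,4E)-2-[3,4-bis(benzyloxy)phenyl]-4-[4-(benzyloxy)-3-methoxybenzylidene]-3-{[(triisopropylsilyl)oxy]methyl}oxolane
Conditions: TsCl (1.05 equiv), Et3N, DMAP (cat.), CH2Cl2, 0 °C; then NaH, THF, 0 °C → rt
Reagents that add atoms: none
Why: Williamson cycloetherification: the primary allylic OH is sulfonylated selectively and the C7' alkoxide displaces at C9 (5-exo-tet SN2), so the C7'–O bond is never broken and C7' is retained.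

**Step 8**
Reactants: 10, (E)-arylidene oxolane
Product: 11, (R)-[4-(benzyloxy)-3-methoxyphenyl][(3R,4R,5S)-5-[3,4-bis(benzyloxy)phenyl]-4-{[(triisopropylsilyl)oxy]methyl}oxolan-3-yl]methanol
Conditions: BH3·THF, THF, 0 °C → rt; then NaOH, H2O2, 0 °C
Reagents that add atoms: hydrogen peroxide, OO (supplies the C7 oxygen; borane supplies only H)
Why: Hydroboration–oxidation: boron adds to the benzylic CH (C7) rather than the fully substituted ring carbon, from the face anti to the CH2OTIPS group (held pseudo-axial by A1,3 strain with the cis aryl); concerted syn addition across the E alkene then fixes C8 (ring H anti to C9', i.e. 3,4-cis) and C7 (R), and oxidation proceeds with retention.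

**Step 9**
Reactants: 11, TIPS ether
Product: 12, (R)-[4-(benzyloxy)-3-methoxyphenyl][(3R,4R,5S)-5-[3,4-bis(benzyloxy)phenyl]-4-(hydroxymethyl)oxolan-3-yl]methanol
Conditions: TBAF, THF, 0 °C → rt
Reagents that add atoms: none
Why: Fluoride desilylation while the phenols are still benzyl-protected, so no base-sensitive catechol is exposed.

**Step 10**
Reactants: 12, tri-O-benzyl diol
Product: 13, 4-[(2S,3R,4R)-4-[(R)-hydroxy(4-hydroxy-3-methoxyphenyl)methyl]-3-(hydroxymethyl)oxolan-2-yl]benzene-1,2-diol
Conditions: H2 (1 atm), 10% Pd/C, EtOAc–MeOH, rt (stop after 3 equiv H2)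
Reagents that add atoms: none
Why: Neutral hydrogenolysis of the three aryl benzyl ethers, which is faster than cleavage of the benzylic alcohol or the 2-aryl oxolane C–O bond; no stereocentre is affected.

## Compound list

1 | 4-(benzyloxy)-3-methoxybenzaldehyde | COc1cc(C=O)ccc1OCc1ccccc1 | starting material
2 | dimethyl succinate | COC(=O)CCC(=O)OC | starting material
3 | (2E)-2-[4-(benzyloxy)-3-methoxybenzylidene]butanedioic acid | COc1cc(/C=C(/C(=O)O)CC(=O)O)ccc1OCc1ccccc1 | intermediate
4 | (3E)-3-[4-(benzyloxy)-3-methoxybenzylidene]oxolane-2,5-dione | COc1cc(/C=C2/C(=O)OC(=O)C2)ccc1OCc1ccccc1 | intermediate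
5 | 3,4-bis(benzyloxy)benzaldehyde | O=Cc1ccc(OCc2ccccc2)c(OCc2ccccc2)c1 | starting material
6 | (2S,3S,4E)-2-[3,4-bis(benzyloxy)phenyl]-4-[4-(benzyloxy)-3-methoxybenzylidene]-5-oxooxolane-3-carboxylic acid | COc1cc(/C=C2/C(=O)O[C@H](c3ccc(OCc4ccccc4)c(OCc4ccccc4)c3)[C@H]2C(=O)O)ccc1OCc1ccccc1 | intermediate
7 | (3E,4R,5S)-5-[3,4-bis(benzyloxy)phenyl]-3-[4-(benzyloxy)-3-methoxybenzylidene]-4-(hydroxymethyl)oxolan-2-one | COc1cc(/C=C2/C(=O)O[C@H](c3ccc(OCc4ccccc4)c(OCc4ccccc4)c3)[C@H]2CO)ccc1OCc1ccccc1 | intermediate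
8 | (3E,4R,5S)-5-[3,4-bis(benzyloxy)phenyl]-3-[4-(benzyloxy)-3-methoxybenzylidene]-4-{[(triisopropylsilyl)oxy]methyl}oxolan-2-one | COc1cc(/C=C2/C(=O)O[C@H](c3ccc(OCc4ccccc4)c(OCc4ccccc4)c3)[C@H]2CO[Si](C(C)C)(C(C)C)C(C)C)ccc1OCc1ccccc1 | intermediate
9 | (1S,2R,3E)-1-[3,4-bis(benzyloxy)phenyl]-3-[4-(benzyloxy)-3-methoxybenzylidene]-2-{[(triisopropylsilyl)oxy]methyl}butane-1,4-diol | COc1cc(/C=C(/CO)[C@H](CO[Si](C(C)C)(C(C)C)C(C)C)[C@H](O)c2ccc(OCc3ccccc3)c(OCc3ccccc3)c2)ccc1OCc1ccccc1 | intermediate
10 | (2S,3R,4E)-2-[3,4-bis(benzyloxy)phenyl]-4-[4-(benzyloxy)-3-methoxybenzylidene]-3-{[(triisopropylsilyl)oxy]methyl}oxolane | COc1cc(/C=C2/CO[C@H](c3ccc(OCc4ccccc4)c(OCc4ccccc4)c3)[C@H]2CO[Si](C(C)C)(C(C)C)C(C)C)ccc1OCc1ccccc1 | intermediate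
11 | (R)-[4-(benzyloxy)-3-methoxyphenyl][(3R,4R,5S)-5-[3,4-bis(benzyloxy)phenyl]-4-{[(triisopropylsilyl)oxy]methyl}oxolan-3-yl]methanol | COc1cc([C@H](O)[C@H]2CO[C@H](c3ccc(OCc4ccccc4)c(OCc4ccccc4)c3)[C@H]2CO[Si](C(C)C)(C(C)C)C(C)C)ccc1OCc1ccccc1 | intermediate
12 | (R)-[4-(benzyloxy)-3-methoxyphenyl][(3R,4R,5S)-5-[3,4-bis(benzyloxy)phenyl]-4-(hydroxymethyl)oxolan-3-yl]methanol | COc1cc([C@H](O)[C@H]2CO[C@H](c3ccc(OCc4ccccc4)c(OCc4ccccc4)c3)[C@H]2CO)ccc1OCc1ccccc1 | intermediate
13 | 4-[(2S,3R,4R)-4-[(R)-hydroxy(4-hydroxy-3-methoxyphenyl)methyl]-3-(hydroxymethyl)oxolan-2-yl]benzene-1,2-diol | COc1cc([C@H](O)[C@H]2CO[C@H](c3ccc(O)c(O)c3)[C@H]2CO)ccc1O | target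

## Summary

Total steps: 10. Longest linear sequence: 10 (1 → 13; aldehyde 5 enters at Step 3).

Steps most likely to fail, with fallbacks:

- **Step 3 (proposed new aldol–lactonisation).** Risks are slow reaction of the electron-rich aldehyde, base-mediated isomerisation of 4 to the arylmethylmaleic anhydride, and insufficient dr/ee. Fallback (known chemistry): stop Step 1 at the Stobbe half-ester, attach (S)-4-benzyloxazolidin-2-one, run the Bu2BOTf/i-Pr2NEt Evans syn-aldol with 5, lactonise onto the conjugated methyl ester (syn aldol gives the trans lactone), and reduce the imide with LiBH4 to rejoin the route at 7.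
- **Step 8 (hydroboration face and regiochemistry).** The C2 aryl sits on the face that must be attacked, so selectivity could be modest. Fallback: install the C7 oxygen at the lactone stage under catalyst control by Cu(I)/chiral bisphosphine conjugate borylation of 8 (B2pin2, NaOt-Bu, MeOH; then NaBO3), with kinetic protonation anti to CH2OTIPS setting C8; then reduce the lactone and close the oxolane by primary-selective sulfonylation.
- **Step 7 (ring closure through an allylic sulfonate).** The 2-arylallyl sulfonate may ionise (SN1/SN2', loss of E geometry). Fallback: avoid the diol by reducing 8 to the lactol (DIBAL-H, 1.1 equiv, −78 °C) and deoxygenating it with Et3SiH/BF3·OEt2 at −78 °C to give 10 directly.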